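**Retrosynthetic overview**
1. Kolanone ⇒ an open-chain, fully alkylated tetraketide (a methyl 3,5,7-trioxo-7-phenylheptanoate with the quaternary carbon at C-2 and a prenyl at C-4). The bond cut is the one between the benzoyl-bearing carbon and the ester carbonyl, i.e. the C6→C1 Claisen cyclisation of benzophenone biosynthesis, run on the alkylated chain so the ring is born dearomatised.
2. Tetraketide ⇒ γ-C-acylation of the dianion of 7-methyl-1-phenyloct-6-ene-1,3-dione (benzoyl starter, one ketide, prenyl) by an enantiopure 2-geranyl-2-prenylmalonyl chloride methyl ester; both C–C bonds are made in one pot.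
3. Diketone ⇒ benzoylacetone dianion + prenyl bromide.
4. Malonyl unit ⇒ tert-butyl methyl malonate: prenylation, enantioselective phase-transfer geranylation (sets the only stereocentre), tert-butyl ester cleavage.
5. Ring order: the phenyl ring is bought; the trione ring is the only ring formed, in the last step.

Assumption: the sense of induction in step 3 is not known for this exact substrate. The route is written for the (S)-diester 7; if the first run gives the mirror image, N-(9-anthracenylmethyl)cinchonidinium chloride is used instead, or geranyl is put on first and prenyl under catalysis. Kolanone is written as the enol tautomer of the target SMILES, in which the stereocentre is R.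

**Route**

Step 1
Reactants: 1 benzoylacetone (1-phenylbutane-1,3-dione); 2 prenyl bromide (1-bromo-3-methylbut-2-ene)
Product: 3 7-methyl-1-phenyloct-6-ene-1,3-dione
Conditions: LiN(iPr)2 (2.2 equiv), THF, 0 °C; then 2 (1.0 equiv), −78 → 0 °C; aq HCl
Reagents that add atoms: none
Why: Hauser–Harris dianion γ-alkylation: the second deprotonation puts the most reactive carbanion on the terminal methyl, which attacks the primary carbon of the allylic bromide (SN2), so the prenyl group sits on the future ring carbon between two ketide carbonyls; no stereocentre is formed.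

Step 2
Reactants: 4 tert-butyl methyl malonate; 2 prenyl bromide
Product: 5 1-tert-butyl 3-methyl 2-(3-methylbut-2-en-1-yl)propanedioate (racemic)
Conditions: 4 (1.3 equiv), NaH (1.0 equiv), THF, 0 °C; then 2 (1.0 equiv), 0 °C → rt
Reagents that add atoms: none
Why: Malonic ester SN2 alkylation with the malonate in excess to suppress dialkylation; the new stereocentre is racemic and is erased by enolisation in step 3.

Step 3
Reactants: 5 racemic prenylmalonate; 6 geranyl bromide ((2E)-1-bromo-3,7-dimethylocta-2,6-diene)
Product: 7 1-tert-butyl 3-methyl (2S)-2-[(2E)-3,7-dimethylocta-2,6-dien-1-yl]-2-(3-methylbut-2-en-1-yl)propanedioate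
Conditions: 6 (1.2 equiv), N-(9-anthracenylmethyl)cinchoninium chloride (C34H33ClN2O, 10 mol %), 50% aq KOH, toluene, −20 °C
Reagents that add atoms: none
Why: Enantioselective phase-transfer α-alkylation of an α-monosubstituted tert-butyl methyl malonate: the chiral ammonium cation ion-pairs with the prochiral enolate, whose faces are distinguished by the tert-butyl versus methyl ester, and geranyl bromide enters from the open face to set the quaternary centre as S.

Step 4
Reactants: 7 (S)-tert-butyl methyl geranyl prenyl malonate
Product: 9 (2R)-2-[(2E)-3,7-dimethylocta-2,6-dien-1-yl]-2-(methoxycarbonyl)-5-methylhex-4-enoic acid, via trimethylsilyl ester 8 (not isolated)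
Conditions: Me3SiOTf (2 equiv), 2,6-lutidine (3 equiv), CH2Cl2, 0 °C → rt; aq citric acid work-up
Reagents that add atoms: trimethylsilyl trifluoromethanesulfonate C[Si](C)(C)OS(=O)(=O)C(F)(F)F (its silyl group stays in 8 only)
Why: Silyl-triflate-induced E1 loss of isobutene from the tert-butyl ester under lutidine buffering, so no free Brønsted acid reaches the trisubstituted alkenes; the methyl ester is inert and the centre has no α-hydrogen, so it cannot epimerise (S → R is only a change of CIP ranking).

Step 5
Reactants: 9 (R)-half-acid methyl ester; 3 7-methyl-1-phenyloct-6-ene-1,3-dione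
Product: 12 kolanone, via acid chloride 10 (not isolated), via open-chain tetraketide ester 11 (not isolated)
Conditions: (a) 9, Me2C=C(Cl)NMe2 (1.0 equiv), CH2Cl2, 0 °C → rt, then evaporate; (b) 3 (2.2 equiv), LiN(iPr)2 (4.4 equiv), THF, −78 → 0 °C, then 10 in THF, −78 → 0 °C; (c) CH3OH, 50 °C; 1 M HCl work-up
Reagents that add atoms: 1-chloro-N,N,2-trimethylprop-1-en-1-amine CC(C)=C(Cl)N(C)C (its chlorine stays in 10 only)
Why: Proposed new method: the γ-carbanion of the diketone dianion is C-acylated by the non-enolisable acid chloride (Harris-type Claisen acylation, the second equivalent of dianion taking up the acidic proton of the product) to give tetraketide 11, whose most acidic methylene (between benzoyl and ketone) then attacks the methyl ester in the C6→C1 Claisen (Dieckmann) cyclisation once methanol allows proton shuttling and rotation of the enolates; the closest known reaction type is the base-mediated Claisen cyclisation of 3,5,7-triketo esters to acylphloroglucinols, and here the quaternary C-2 rules out the competing aldol (resorcylate) closure, any enol lactone is reopened by methoxide, the product is drained as its stable bis-enolate, and the stereocentre from step 3 is carried unchanged.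

**Compound list**
1 | benzoylacetone (1-phenylbutane-1,3-dione) | CC(=O)CC(=O)c1ccccc1 | starting material
2 | prenyl bromide (1-bromo-3-methylbut-2-ene) | CC(C)=CCBr | starting material
3 | 7-methyl-1-phenyloct-6-ene-1,3-dione | CC(C)=CCCC(=O)CC(=O)c1ccccc1 | intermediate
4 | tert-butyl methyl malonate | COC(=O)CC(=O)OC(C)(C)C | starting material
5 | 1-tert-butyl 3-methyl 2-(3-methylbut-2-en-1-yl)propanedioate, racemic | COC(=O)C(CC=C(C)C)C(=O)OC(C)(C)C | intermediate
6 | geranyl bromide ((2E)-1-bromo-3,7-dimethylocta-2,6-diene) | CC(C)=CCC/C(C)=C/CBr | starting material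
7 | 1-tert-butyl 3-methyl (2S)-2-[(2E)-3,7-dimethylocta-2,6-dien-1-yl]-2-(3-methylbut-2-en-1-yl)propanedioate | CC(C)=CCC/C(C)=C/C[C@](C(=O)OC)(CC=C(C)C)C(=O)OC(C)(C)C | intermediate
8 | 1-methyl 3-trimethylsilyl (2S)-2-[(2E)-3,7-dimethylocta-2,6-dien-1-yl]-2-(3-methylbut-2-en-1-yl)propanedioate | CC(C)=CCC/C(C)=C/C[C@](C(=O)OC)(CC=C(C)C)C(=O)O[Si](C)(C)C | intermediate
9 | (2R)-2-[(2E)-3,7-dimethylocta-2,6-dien-1-yl]-2-(methoxycarbonyl)-5-methylhex-4-enoic acid | CC(C)=CCC/C(C)=C/C[C@](C(=O)OC)(CC=C(C)C)C(=O)O | intermediate
10 | methyl (2S)-2-(chlorocarbonyl)-2-[(2E)-3,7-dimethylocta-2,6-dien-1-yl]-5-methylhex-4-enoate | CC(C)=CCC/C(C)=C/C[C@](C(=O)OC)(CC=C(C)C)C(Cl)=O | intermediate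
11 | methyl (2R)-2-[(2E)-3,7-dimethylocta-2,6-dien-1-yl]-2,4-bis(3-methylbut-2-en-1-yl)-3,5,7-trioxo-7-phenylheptanoate (C-4 enolisable, not defined) | CC(C)=CCC/C(C)=C/C[C@](C(=O)OC)(CC=C(C)C)C(=O)C(CC=C(C)C)C(=O)CC(=O)c1ccccc1 | intermediate
12 | kolanone, (2R)-2-[(2E)-3,7-dimethylocta-2,6-dien-1-yl]-5-hydroxy-6-[hydroxy(phenyl)methylidene]-2,4-bis(3-methylbut-2-en-1-yl)cyclohex-4-ene-1,3-dione (enol tautomer as in the target) | CC(C)=CCC/C(C)=C/C[C@]1(CC=C(C)C)C(=O)C(CC=C(C)C)=C(O)/C(=C(\O)c2ccccc2)C1=O | target

**Count**
Total steps: 5. Longest linear sequence: 4 (steps 2, 3, 4, 5 from compound 4); step 1 is a one-step side branch.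

**Steps most likely to fail, with fallbacks**

Step 5 (highest risk). The hindered acid chloride may O-acylate the dianion, or the open tetraketide may lactonise or cleave by retro-Claisen instead of closing. The fallback sets out from 2 and 6 and comes back at 12. Commercial 2,4,6-trihydroxybenzophenone is C-prenylated twice with 2 (aq KOH, 0 °C) to 3,5-diprenyl-2,4,6-trihydroxybenzophenone F1, whose two prenylated ring carbons are homotopic. Catalytic enantioselective alkylative dearomatisation with 6 under chiral ion-pair control (N-(9-anthracenylmethyl)cinchoninium chloride, CsOH·H2O, toluene/CH2Cl2, −50 °C) then puts the geranyl group on one of them and gives 12. The stereocentre is then set on the ring, not in the chain, and the enantioselectivity of that alkylation is itself unproven.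

Step 3. Geranyl and prenyl are similar in size and the ester pair is only tert-butyl versus methyl, so the ee may be inadequate. The fallback sets out from 5 and comes back at 7. Compound 5 is geranylated without a chiral catalyst (NaH, THF, 6) to the racemic diester F2. F2 is resolved by preparative chromatography on a chiral stationary phase (supercritical CO2/iPrOH, amylose carbamate column), and the (S)-enantiomer is 7.

Step 4. Traces of triflic acid could cyclise the liberated acid onto a prenyl alkene, or cleavage could stall. The fallback sets out from 7 and comes back at 12, replacing step 5 as well, and uses base only. The methyl ester of 7 is saponified (LiOH, THF/H2O, 40 °C; the tert-butyl ester is inert) to (2S)-2-(tert-butoxycarbonyl)-2-geranyl-5-methylhex-4-enoic acid F3. F3 is converted with the same chloro-enamine to its acid chloride F4, which C-acylates the central carbon of 3 under soft enolisation (MgCl2, NEt3, CH2Cl2) to give the 2-acyl-1,3-diketone F5. LiN(iPr)2 (2.2 equiv, THF, −78 °C → rt) then forms the enolate plus the terminal α'-carbanion, which closes on the tert-butyl ester with loss of tert-butoxide to give 12. The two Claisen bonds are made in reverse order, so the same enantiomer 7 still gives (R)-kolanone: the former methyl ester carbon again ends next to the benzoyl-bearing carbon. Closure onto a tert-butyl ester is the weak point of this fallback.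

**Further compounds**
F1 | step 5 | 3,5-diprenyl-2,4,6-trihydroxybenzophenone | O=C(c1ccccc1)c1c(O)c(CC=C(C)C)c(O)c(CC=C(C)C)c1O
F2 | step 3 | racemic 1-tert-butyl 3-methyl 2-[(2E)-3,7-dimethylocta-2,6-dien-1-yl]-2-(3-methylbut-2-en-1-yl)propanedioate | CC(C)=CCC/C(C)=C/CC(C(=O)OC)(CC=C(C)C)C(=O)OC(C)(C)C
F3 | step 4 | (2S)-2-(tert-butoxycarbonyl)-2-[(2E)-3,7-dimethylocta-2,6-dien-1-yl]-5-methylhex-4-enoic acid | CC(C)=CCC/C(C)=C/C[C@](C(=O)O)(CC=C(C)C)C(=O)OC(C)(C)C
F4 | step 4 | tert-butyl (2R)-2-(chlorocarbonyl)-2-[(2E)-3,7-dimethylocta-2,6-dien-1-yl]-5-methylhex-4-enoate | CC(C)=CCC/C(C)=C/C[C@](C(Cl)=O)(CC=C(C)C)C(=O)OC(C)(C)C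
F5 | step 4 | tert-butyl (2S)-4-benzoyl-2-[(2E)-3,7-dimethylocta-2,6-dien-1-yl]-9-methyl-2-(3-methylbut-2-en-1-yl)-3,5-dioxodec-8-enoate | CC(C)=CCC/C(C)=C/C[C@](C(=O)C(C(=O)c1ccccc1)C(=O)CCC=C(C)C)(CC=C(C)C)C(=O)OC(C)(C)C
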